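**Strategy.** The route rests on disconnecting the C4–C5 bond of the cyclohexane ring, which in the target carries two trans oxygens. Ring-closing metathesis forms C4=C5 and closes the only carbocycle in one operation from an open-chain diene in which C1 (quaternary, from D-malic acid) and C3 (from a catalyst-controlled ynone reduction) are already fixed. The precursor is methyl (2R,4R)-2-allyl-2-hydroxy-4-silyloxyhex-5-enoate; the silyl ether keeps the 4-oxygen from lactonising onto the ester. The cis C1/C3 hydroxyls then steer an epoxide to their face, the C1 carboxyl opens it at C5, and benzyl quinate is galloylated and hydrogenolysed.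

Key step: step 8

Remark 1: ring atoms are numbered as in quinic acid (C1 quaternary; C3, C4, C5 oxygenated); the target SMILES is the 3,4,5-tri-O-galloyl ester of (−)-quinic acid (1-OH, 3-O, 4-O on one face; 5-O and CO2H on the other), for which (R)-malic acid is the correct source of C1.
Remark 2: 3,4,5-tris(benzyloxy)benzoic acid (perbenzylated gallic acid) is taken as a purchased compound.

**Step 1**
Reactants: 1 D-malic acid; 2 pivalaldehyde
Product: 3 (2R,4R)-2-tert-butyl-5-oxo-1,3-dioxolane-4-acetic acid
Conditions: t-BuCHO, p-TsOH (cat.), H2SO4 (cat.), pentane, reflux, Dean–Stark; recrystallise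
Reagents that add atoms: pivalaldehyde (2), CC(C)(C)C=O
Why: Acid-catalysed acetalisation of the α-hydroxy acid unit closes the five-membered dioxolanone in preference to the six-membered alternative, and the new acetal carbon equilibrates to the cis isomer (tert-butyl and CH2CO2H on one face), which crystallises.

**Step 2**
Reactants: 3 (2R,4R)-2-tert-butyl-5-oxo-1,3-dioxolane-4-acetic acid; 4 allyl bromide
Product: 6 (2R,4R)-4-allyl-2-tert-butyl-5-oxo-1,3-dioxolane-4-acetic acid, via dilithium enolate carboxylate 5 (not isolated)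
Conditions: LiN(SiMe3)2 (2.2 equiv), THF, −78 °C; allyl bromide, −78 to −30 °C; aq. HCl
Reagents that add atoms: allyl bromide (4), C=CCBr
Why: Dioxolanone enolate alkylation with self-regeneration of the stereocentre: the planar enolate is allylated on the face away from the tert-butyl group, so allyl takes the place of the former hydrogen (retention at the future C1), while the carboxylate shields the side-chain α-protons.

**Step 3**
Reactants: 6 (2R,4R)-4-allyl-2-tert-butyl-5-oxo-1,3-dioxolane-4-acetic acid; 7 trimethylsilylacetylene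
Product: 9 (2R,5R)-5-allyl-2-tert-butyl-5-[2-oxo-4-(trimethylsilyl)but-3-yn-1-yl]-1,3-dioxolan-4-one, via acid chloride 8 (not isolated)
Conditions: (COCl)2, DMF (cat.), CH2Cl2, 0 °C to rt, evaporate; then Me3SiC≡CH, PdCl2(PPh3)2 (2 mol%), CuI (4 mol%), Et3N, THF, rt
Reagents that add atoms: trimethylsilylacetylene (7), C#C[Si](C)(C)C
Why: Acid chloride formation followed by acyl Sonogashira coupling gives the ynone without any strong nucleophile, so the dioxolanone carbonyl and the allyl group are left alone and no stereocentre is touched.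

**Step 4**
Reactants: 9 (2R,5R)-5-allyl-2-tert-butyl-5-[2-oxo-4-(trimethylsilyl)but-3-yn-1-yl]-1,3-dioxolan-4-one
Product: 10 (2R,5R)-5-allyl-2-tert-butyl-5-[(2R)-2-hydroxy-4-(trimethylsilyl)but-3-yn-1-yl]-1,3-dioxolan-4-one
Conditions: Ru[(R,R)-TsDPEN](p-cymene) (2 mol%, base-free amido complex), i-PrOH, rt; short silica plug, used at once
Reagents that add atoms: none
Why: Noyori asymmetric transfer hydrogenation of an alkynyl ketone is catalyst-controlled, the alkynyl group playing the part of the aryl group in the usual model, so the (R,R) catalyst should give the (R)-carbinol (future C3) whatever the preference of the remote quaternary centre; base-free conditions spare the β-oxygenated ynone.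

**Step 5**
Reactants: 10 (2R,5R)-5-allyl-2-tert-butyl-5-[(2R)-2-hydroxy-4-(trimethylsilyl)but-3-yn-1-yl]-1,3-dioxolan-4-one
Product: 11 (2R,5R)-5-allyl-2-tert-butyl-5-[(2R)-2-[(tert-butyldimethylsilyl)oxy]-4-(trimethylsilyl)but-3-yn-1-yl]-1,3-dioxolan-4-one
Conditions: TBSOTf, 2,6-lutidine, CH2Cl2, −78 to 0 °C
Reagents that add atoms: tert-butyldimethylsilyl triflate, CC(C)(C)[Si](C)(C)OS(=O)(=O)C(F)(F)F
Why: Silylation with a silyl triflate and a hindered pyridine is fast at low temperature and caps the γ-hydroxyl before it can acylate itself on the dioxolanone carbonyl; from here on no open-chain compound can lactonise.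

**Step 6**
Reactants: 11 (2R,5R)-5-allyl-2-tert-butyl-5-[(2R)-2-[(tert-butyldimethylsilyl)oxy]-4-(trimethylsilyl)but-3-yn-1-yl]-1,3-dioxolan-4-one
Product: 12 methyl (2R,4R)-2-allyl-4-[(tert-butyldimethylsilyl)oxy]-2-hydroxyhex-5-ynoate
Conditions: NaOMe (0.3 equiv), MeOH, 0 °C to rt
Reagents that add atoms: methanol, CO
Why: Methoxide-catalysed transesterification opens the dioxolanone to the methyl ester and tertiary alcohol with loss of pivalaldehyde, and the same base cleaves the alkynyl C–Si bond, while the secondary TBS ether is inert to methoxide.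

**Step 7**
Reactants: 12 methyl (2R,4R)-2-allyl-4-[(tert-butyldimethylsilyl)oxy]-2-hydroxyhex-5-ynoate
Product: 13 methyl (2R,4R)-2-allyl-4-[(tert-butyldimethylsilyl)oxy]-2-hydroxyhex-5-enoate
Conditions: H2 (1 atm), Lindlar catalyst (Pd on CaCO3, poisoned with Pb(OAc)2), quinoline, EtOAc, rt, stopped after one equivalent of H2
Reagents that add atoms: none
Why: Lindlar semi-hydrogenation reduces the terminal alkyne much faster than a monosubstituted alkene on the poisoned palladium surface, so the allyl group should survive if uptake is stopped at one equivalent.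

**Step 8 (key step)**
Reactants: 13 methyl (2R,4R)-2-allyl-4-[(tert-butyldimethylsilyl)oxy]-2-hydroxyhex-5-enoate
Product: 14 methyl (1R,3R)-3-[(tert-butyldimethylsilyl)oxy]-1-hydroxycyclohex-4-ene-1-carboxylate
Conditions: second-generation Grubbs catalyst (H2IMes)(PCy3)Cl2Ru=CHPh (3 mol%), CH2Cl2 (0.01 M), 40 °C
Reagents that add atoms: none
Why: The ruthenium benzylidene exchanges onto the unhindered allyl terminus, the new alkylidene adds [2+2] to the vinyl group beside the silyloxy carbon, and cycloreversion of the ruthenacyclobutane releases the cyclohexene with loss of ethylene. The closest known reaction type is ring-closing metathesis of 1,7-dienes bearing an allylic oxygen and a quaternary carbinol, as used for cyclohexenols and carbasugars. The six-membered carbocycle closes by joining the two terminal alkene carbons as C4=C5, an unstrained closure with no bridged or fused ring. No stereocentre is formed; C1 and C3 arrive set and are not epimerised under neutral conditions. The selectivity needed is ring closure over intermolecular metathesis and over alkene migration: the quaternary C1 (gem-disubstituent effect), high dilution and escape of ethylene secure it, and the silyl ether both blocks the γ-lactone that would hold allyl and vinyl trans on a five-membered ring and prevents isomerisation of a free allylic alcohol to a ketone.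

**Step 9**
Reactants: 14 methyl (1R,3R)-3-[(tert-butyldimethylsilyl)oxy]-1-hydroxycyclohex-4-ene-1-carboxylate
Product: 15 methyl (1R,3R)-1,3-dihydroxycyclohex-4-ene-1-carboxylate
Conditions: HF·pyridine, pyridine, THF, 0 °C to rt
Reagents that add atoms: none
Why: Fluoride-driven silyl ether cleavage under buffered, non-basic conditions frees the allylic hydroxyl, which in the ring is trans to the ester and therefore cannot lactonise.

**Step 10**
Reactants: 15 methyl (1R,3R)-1,3-dihydroxycyclohex-4-ene-1-carboxylate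
Product: 16 methyl (1S,3R,4R,5S)-4,5-epoxy-1,3-dihydroxycyclohexane-1-carboxylate
Conditions: VO(acac)2 (5 mol%), t-BuOOH (decane), CH2Cl2, 0 °C to rt
Reagents that add atoms: tert-butyl hydroperoxide, CC(C)(C)OO
Why: Vanadium-catalysed hydroxyl-directed epoxidation delivers the peroxide oxygen from a vanadate ester of the allylic C3 hydroxyl, reinforced by the cis homoallylic C1 hydroxyl, so both new C–O bonds at C4 and C5 form on the face of these hydroxyls.

**Step 11**
Reactants: 16 methyl (1S,3R,4R,5S)-4,5-epoxy-1,3-dihydroxycyclohexane-1-carboxylate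
Product: 18 (−)-quinide [(1S,3R,4R,5R)-1,3,4-trihydroxy-6-oxabicyclo[3.2.1]octan-7-one], via lithium epoxy carboxylate 17 (not isolated)
Conditions: LiOH (1.1 equiv), THF/H2O, 0 °C; then 1 M HCl to pH 2, rt
Reagents that add atoms: lithium hydroxide, [Li+].[OH-]
Why: Ester saponification followed by acid-promoted intramolecular epoxide opening: the C1 carboxyl lies on the face opposite the epoxide oxygen and attacks C5 from the rear in a 5-exo, trans-diaxial sense (inversion at C5, C4–O kept cis to C3–O), the known lactonisation of 3,4-epoxycyclohexanecarboxylic acids, while attack at C4 is disfavoured by the adjacent C3–O bond.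

**Step 12**
Reactants: 18 (−)-quinide; 19 benzyl bromide
Product: 21 benzyl (−)-quinate, via cesium quinate 20 (not isolated)
Conditions: CsOH·H2O (1.0 equiv), H2O/MeOH, rt, evaporate; then BnBr, DMF, rt
Reagents that add atoms: cesium hydroxide, [Cs+].[OH-]; benzyl bromide (19), BrCc1ccccc1
Why: Hydroxide opens the strained γ-lactone by acyl–oxygen cleavage (no stereocentre involved) and the cesium carboxylate is O-benzylated by SN2 in DMF, the neutral hydroxyls being unreactive without a stronger base; any quinic acid carried over from step 11 converges here.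

**Step 13**
Reactants: 21 benzyl (−)-quinate; 22 3,4,5-tris(benzyloxy)benzoic acid (3.6 equiv)
Product: 23 benzyl 3,4,5-tris-O-[3,4,5-tris(benzyloxy)benzoyl]-(−)-quinate
Conditions: EDC·HCl, DMAP, CH2Cl2, rt to 40 °C
Reagents that add atoms: 3,4,5-tris(benzyloxy)benzoic acid (22), OC(=O)c1cc(OCc2ccccc2)c(OCc2ccccc2)c(OCc2ccccc2)c1
Why: Steglich esterification acylates the three secondary hydroxyls, whereas the tertiary C1 hydroxyl, hindered and α to an ester, should stay free under these mild conditions.

**Step 14**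
Reactants: 23 benzyl 3,4,5-tris-O-[3,4,5-tris(benzyloxy)benzoyl]-(−)-quinate
Product: 24 3,4,5-tri-O-galloyl-(−)-quinic acid (CNP0148451.1)
Conditions: H2 (1 atm), Pd on carbon (10%), THF/MeOH, rt
Reagents that add atoms: none
Why: Catalytic hydrogenolysis cleaves the nine benzyl ethers and the benzyl ester at their benzylic C–O bonds under neutral conditions that should neither cleave nor shift the galloyl esters.

**Compound list**

1 | D-malic acid, (R)-2-hydroxybutanedioic acid | O[C@H](CC(O)=O)C(O)=O | starting material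
2 | pivalaldehyde | CC(C)(C)C=O | starting material
3 | (2R,4R)-2-tert-butyl-5-oxo-1,3-dioxolane-4-acetic acid (tert-butyl cis to CH2CO2H) | OC(=O)C[C@H]1O[C@@H](C(C)(C)C)OC1=O | intermediate
4 | allyl bromide | C=CCBr | starting material
5 | dilithium enolate carboxylate of 3 (acetal carbon R) | [Li+].[Li+].[O-]C(=O)CC1=C([O-])O[C@H](C(C)(C)C)O1 | intermediate (not isolated)
6 | (2R,4R)-4-allyl-2-tert-butyl-5-oxo-1,3-dioxolane-4-acetic acid (allyl trans to tert-butyl) | OC(=O)C[C@@]1(CC=C)O[C@@H](C(C)(C)C)OC1=O | intermediate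
7 | trimethylsilylacetylene | C#C[Si](C)(C)C | starting material
8 | acid chloride of 6 | ClC(=O)C[C@@]1(CC=C)O[C@@H](C(C)(C)C)OC1=O | intermediate (not isolated)
9 | (2R,5R)-5-allyl-2-tert-butyl-5-[2-oxo-4-(trimethylsilyl)but-3-yn-1-yl]-1,3-dioxolan-4-one | C[Si](C)(C)C#CC(=O)C[C@@]1(CC=C)O[C@@H](C(C)(C)C)OC1=O | intermediate
10 | (2R,5R)-5-allyl-2-tert-butyl-5-[(2R)-2-hydroxy-4-(trimethylsilyl)but-3-yn-1-yl]-1,3-dioxolan-4-one | C[Si](C)(C)C#C[C@H](O)C[C@@]1(CC=C)O[C@@H](C(C)(C)C)OC1=O | intermediate
11 | (2R,5R)-5-allyl-2-tert-butyl-5-[(2R)-2-[(tert-butyldimethylsilyl)oxy]-4-(trimethylsilyl)but-3-yn-1-yl]-1,3-dioxolan-4-one | C[Si](C)(C)C#C[C@H](O[Si](C)(C)C(C)(C)C)C[C@@]1(CC=C)O[C@@H](C(C)(C)C)OC1=O | intermediate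
12 | methyl (2R,4R)-2-allyl-4-[(tert-butyldimethylsilyl)oxy]-2-hydroxyhex-5-ynoate | C#C[C@H](O[Si](C)(C)C(C)(C)C)C[C@@](O)(C(=O)OC)CC=C | intermediate
13 | methyl (2R,4R)-2-allyl-4-[(tert-butyldimethylsilyl)oxy]-2-hydroxyhex-5-enoate (metathesis precursor) | C=C[C@H](O[Si](C)(C)C(C)(C)C)C[C@@](O)(C(=O)OC)CC=C | intermediate
14 | methyl (1R,3R)-3-[(tert-butyldimethylsilyl)oxy]-1-hydroxycyclohex-4-ene-1-carboxylate (1-OH cis to 3-O) | COC(=O)[C@@]1(O)CC=C[C@H](O[Si](C)(C)C(C)(C)C)C1 | intermediate
15 | methyl (1R,3R)-1,3-dihydroxycyclohex-4-ene-1-carboxylate (cis-diol) | COC(=O)[C@@]1(O)CC=C[C@H](O)C1 | intermediate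
16 | methyl (1S,3R,4R,5S)-4,5-epoxy-1,3-dihydroxycyclohexane-1-carboxylate (epoxide oxygen cis to both hydroxyls) | COC(=O)[C@@]1(O)C[C@@H]2O[C@@H]2[C@H](O)C1 | intermediate
17 | lithium (1S,3R,4R,5S)-4,5-epoxy-1,3-dihydroxycyclohexane-1-carboxylate | [Li+].[O-]C(=O)[C@@]1(O)C[C@@H]2O[C@@H]2[C@H](O)C1 | intermediate (not isolated)
18 | (−)-quinide, (1S,3R,4R,5R)-1,3,4-trihydroxy-6-oxabicyclo[3.2.1]octan-7-one | O=C1O[C@@H]2C[C@@]1(O)C[C@@H](O)[C@H]2O | intermediate
19 | benzyl bromide | BrCc1ccccc1 | starting material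
20 | cesium (−)-quinate | O[C@@H]1C[C@](O)(C(=O)[O-])C[C@@H](O)[C@H]1O.[Cs+] | intermediate (not isolated)
21 | benzyl (−)-quinate (1-OH, 3-OH, 4-OH on one face; 5-OH and ester on the other; 3R,5R) | O[C@@H]1C[C@](O)(C(=O)OCc2ccccc2)C[C@@H](O)[C@H]1O | intermediate
22 | 3,4,5-tris(benzyloxy)benzoic acid | OC(=O)c1cc(OCc2ccccc2)c(OCc2ccccc2)c(OCc2ccccc2)c1 | starting material
23 | benzyl 3,4,5-tris-O-[3,4,5-tris(benzyloxy)benzoyl]-(−)-quinate | O=C(O[C@@H]1C[C@](O)(C(=O)OCc2ccccc2)C[C@@H](OC(=O)c2cc(OCc3ccccc3)c(OCc3ccccc3)c(OCc3ccccc3)c2)[C@H]1OC(=O)c1cc(OCc2ccccc2)c(OCc2ccccc2)c(OCc2ccccc2)c1)c1cc(OCc2ccccc2)c(OCc2ccccc2)c(OCc2ccccc2)c1 | intermediate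
24 | 3,4,5-tri-O-galloyl-(−)-quinic acid (CNP0148451.1) | O=C(O[C@@H]1C[C@](O)(C(=O)O)C[C@@H](OC(=O)c2cc(O)c(O)c(O)c2)[C@H]1OC(=O)c1cc(O)c(O)c(O)c1)c1cc(O)c(O)c(O)c1 | target

**Step count.** Total: 14 steps. Longest linear sequence: 14 steps, from D-malic acid (acid 22 is bought).

**Steps most likely to fail**

Step 4. The hydroxyl created by the reduction sits γ to the dioxolanone carbonyl and may acylate itself, with loss of pivalaldehyde, before it is silylated; in addition, catalyst-controlled face selectivity beside a β-quaternary carbon is untested. Fallback, setting out from 10: the self-acylation is not fought but driven to completion (p-TsOH cat., CH2Cl2), giving (3R,5R)-3-allyl-3-hydroxy-5-[(trimethylsilyl)ethynyl]oxolan-2-one F1, which stores both stereocentres. LiOH in aqueous THF opens the lactone and cleaves the alkynyl silane to lithium (2R,4R)-2-allyl-2,4-dihydroxyhex-5-ynoate F2, which as a salt cannot re-lactonise. TBSCl and imidazole in DMF silylate the carboxylate and the secondary hydroxyl to tert-butyldimethylsilyl (2R,4R)-2-allyl-4-[(tert-butyldimethylsilyl)oxy]-2-hydroxyhex-5-ynoate F3. K2CO3 in aqueous methanol cleaves only the silyl ester to (2R,4R)-2-allyl-4-[(tert-butyldimethylsilyl)oxy]-2-hydroxyhex-5-ynoic acid F4, and Me3SiCHN2 in MeOH/toluene gives the methyl ester, rejoining the route at 12.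

Step 8. Intermolecular metathesis at the allyl terminus may give oligomers, or the alkylidene formed there may be held as a chelate by the neighbouring hydroxy ester and stall the catalyst. Fallback, setting out from 11: the ring is closed while hydroxyl and carboxyl are still tied back in the dioxolanone (spiro-annulation). AgNO3 (cat.) in acetone/H2O removes the alkynyl silane without opening the dioxolanone, giving (2R,5R)-5-allyl-2-tert-butyl-5-[(2R)-2-[(tert-butyldimethylsilyl)oxy]but-3-yn-1-yl]-1,3-dioxolan-4-one F5. Lindlar semi-hydrogenation gives (2R,5R)-5-allyl-2-tert-butyl-5-[(2R)-2-[(tert-butyldimethylsilyl)oxy]but-3-en-1-yl]-1,3-dioxolan-4-one F6. Metathesis with the same catalyst gives (2R,5R,9R)-2-tert-butyl-9-[(tert-butyldimethylsilyl)oxy]-1,3-dioxaspiro[4.5]dec-7-en-4-one F7, and NaOMe in MeOH opens the dioxolanone to rejoin the route at 14.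

Step 11. After saponification, external hydroxide or water may open the epoxide, the lactone may be hydrolysed further, or the carboxylate may attack C4, so that clean lactonisation is lost. Fallback, setting out from 16: the epoxide is opened intermolecularly with water under acid catalysis (dilute HClO4, THF/H2O). Trans-diaxial attack at C5, the carbon remote from the C3 hydroxyl, should give methyl (−)-quinate F8. CsOH·H2O in aqueous methanol saponifies it to cesium quinate, rejoining the route at 20 before benzylation to 21.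

**Further compounds**

F1 | step 4 | (3R,5R)-3-allyl-3-hydroxy-5-[(trimethylsilyl)ethynyl]oxolan-2-one | C[Si](C)(C)C#C[C@H]1C[C@](O)(CC=C)C(=O)O1
F2 | step 4 | lithium (2R,4R)-2-allyl-2,4-dihydroxyhex-5-ynoate | C#C[C@H](O)C[C@@](O)(C(=O)[O-])CC=C.[Li+]
F3 | step 4 | tert-butyldimethylsilyl (2R,4R)-2-allyl-4-[(tert-butyldimethylsilyl)oxy]-2-hydroxyhex-5-ynoate | C#C[C@H](O[Si](C)(C)C(C)(C)C)C[C@@](O)(C(=O)O[Si](C)(C)C(C)(C)C)CC=C
F4 | step 4 | (2R,4R)-2-allyl-4-[(tert-butyldimethylsilyl)oxy]-2-hydroxyhex-5-ynoic acid | C#C[C@H](O[Si](C)(C)C(C)(C)C)C[C@@](O)(C(=O)O)CC=C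
F5 | step 8 | (2R,5R)-5-allyl-2-tert-butyl-5-[(2R)-2-[(tert-butyldimethylsilyl)oxy]but-3-yn-1-yl]-1,3-dioxolan-4-one | C#C[C@H](O[Si](C)(C)C(C)(C)C)C[C@@]1(CC=C)O[C@@H](C(C)(C)C)OC1=O
F6 | step 8 | (2R,5R)-5-allyl-2-tert-butyl-5-[(2R)-2-[(tert-butyldimethylsilyl)oxy]but-3-en-1-yl]-1,3-dioxolan-4-one | C=C[C@H](O[Si](C)(C)C(C)(C)C)C[C@@]1(CC=C)O[C@@H](C(C)(C)C)OC1=O
F7 | step 8 | (2R,5R,9R)-2-tert-butyl-9-[(tert-butyldimethylsilyl)oxy]-1,3-dioxaspiro[4.5]dec-7-en-4-one | CC(C)(C)[Si](C)(C)O[C@H]1C=CC[C@]2(C1)O[C@@H](C(C)(C)C)OC2=O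
F8 | step 11 | methyl (−)-quinate | O[C@@H]1C[C@](O)(C(=O)OC)C[C@@H](O)[C@H]1O
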